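**Plan**

- Atoms are numbered as in 2H-chromene (O1, C2, C3, C4, C4a, C5 to C8, C8a; the benzene ring is ring A). The retrosynthesis cuts, in this order: the C7–CH2 bond of the arylethyl chain; the C6–CH2 bond of the prenyl group, traced back by a [3,3] shift to a 1,1-dimethylallyl ether on O5; then O1–C2 together with the C4–C3 bond of the pyran ring.
- Enabling feature: in ring A, C4a (which carries C4) lies between C8a–O1 and C5–OH, so C4 is the formyl carbon of a 2,6-dioxygenated benzaldehyde. A free phenol ortho to a formyl group can bind an alkenylboronic acid, receive its alkenyl group at the formyl carbon and then close the pyran ring through an ortho-quinone methide. C2 with its two methyl groups is the β-carbon of 2-methylprop-1-enylboronic acid.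
- The second ring-A oxygen is capped as a 1,1-dimethylallyl ether so that only one phenol can become O1. This helper is not discarded: it is moved to C6 as the prenyl group.
- Forward: ring A is bought as 4-bromo-2,6-dimethoxybenzaldehyde; the pyran ring forms in step 4, the prenyl group reaches C6 in step 5, and the 4-hydroxyphenylethyl chain is joined to C7 last by B-alkyl Suzuki coupling.
- Stereochemistry: the target has no stereocentre and no alkene with E/Z isomerism (C3=C4 is cis within the ring), so none has to be set.

Key step: step 4

**Route**

Step 1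
Reactants: 1 4-bromo-2,6-dimethoxybenzaldehyde
Product: 2 4-bromo-2,6-dihydroxybenzaldehyde
Conditions: AlCl3 (4 equiv), CH2Cl2, 0 °C to rt; aq. HCl
Reagents that add atoms: none
Why: AlCl3 binds the formyl oxygen and each flanking methoxy oxygen in a six-membered chelate, so chloride removes both methyl groups by SN2 attack (chelation-assisted Lewis acid cleavage of aryl methyl ethers ortho to a carbonyl group) while the aldehyde and the aryl bromide stay untouched.

Step 2
Reactants: 3 2-methylbut-3-en-2-ol
Product: 4 tert-butyl 2-methylbut-3-en-2-yl carbonate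
Conditions: n-BuLi (1.05 equiv), THF, 0 °C; Boc2O (1.1 equiv), 0 °C to rt
Reagents that add atoms: di-tert-butyl dicarbonate (Boc2O), CC(C)(C)OC(=O)OC(=O)OC(C)(C)C
Why: The lithium alkoxide of the tertiary allylic alcohol attacks Boc2O at a carbonyl carbon and expels tert-butyl carbonate (alkoxide acylation to a mixed carbonate), the usual way to activate this alcohol for allyl-palladium chemistry.

Step 3
Reactants: 2 4-bromo-2,6-dihydroxybenzaldehyde; 4 tert-butyl 2-methylbut-3-en-2-yl carbonate
Product: 5 4-bromo-2-hydroxy-6-[(2-methylbut-3-en-2-yl)oxy]benzaldehyde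
Conditions: Pd(PPh3)4 (2 mol %), 4 (1.1 equiv), THF, 0 °C, short reaction time
Reagents that add atoms: none
Why: Zerovalent palladium ionises the tertiary allylic carbonate (Tsuji–Trost O-allylation), the tert-butoxide set free by loss of CO2 deprotonates the one phenol of 2 that is not held in the hydrogen bond to the formyl oxygen, and this phenoxide attacks the more substituted allyl terminus under kinetic control at 0 °C to give the 1,1-dimethylallyl ether, the remaining chelated phenol being too poor a nucleophile for a second alkylation.

Step 4
Reactants: 5 4-bromo-2-hydroxy-6-[(2-methylbut-3-en-2-yl)oxy]benzaldehyde; 6 (2-methylprop-1-en-1-yl)boronic acid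
Product: 9 7-bromo-2,2-dimethyl-5-[(2-methylbut-3-en-2-yl)oxy]-2H-chromene, via Mannich base 7 (not isolated), via ortho-quinone methide 8 (not isolated)
Conditions: 6 (1.5 equiv), Bn2NH (20 mol %), 1,4-dioxane, 65 °C, Ar
Reagents that add atoms: none
Why: Dibenzylamine condenses with the formyl group of 5 to an iminium ion while the free ortho-phenol binds 6 as a tetracoordinate boronate, which hands its 2-methylprop-1-enyl group to the iminium carbon within the complex (Petasis borono-Mannich reaction) and so makes the C4–C3 bond in 7. On warming, 7 loses dibenzylamine, helped by the phenol and by the allylic, dimethyl-stabilised character of the benzylic carbon, to give the ortho-quinone methide 8, and the amine returns to the cycle. 8 is a 1-oxatriene that closes the pyran ring by thermal disrotatory oxa-6π electrocyclisation, which forms the O1–C2 bond, restores the aromatic ring and leaves C3=C4 cis within the ring; the closest known reaction type is the amine-catalysed condensation of salicylaldehydes with alkenylboronic acids to 2H-chromenes. No stereocentre is formed. The step needs regioselectivity between the two oxygens that flank the formyl carbon, and this is secured because only one of them is a free phenol, the other being capped as the 1,1-dimethylallyl ether; it also needs that ether to stay in place, which the temperature of 65 °C, well below that of the later [3,3] shift, should ensure, and the aryl bromide is inert.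

Step 5
Reactants: 9 7-bromo-2,2-dimethyl-5-[(2-methylbut-3-en-2-yl)oxy]-2H-chromene
Product: 11 7-bromo-2,2-dimethyl-6-(3-methylbut-2-en-1-yl)-2H-chromen-5-ol, via dienone 10 (not isolated)
Conditions: PhMe, 120 °C, sealed tube, Ar
Reagents that add atoms: none
Why: Aromatic Claisen rearrangement: the [3,3] shift of the 1,1-dimethylallyl aryl ether delivers the allyl unit with allylic inversion, as a normal prenyl group, to C6, the only ortho carbon that carries hydrogen, and dienone 10 tautomerises to the phenol, whereas a shift to the ring-fusion carbon C4a cannot be followed by enolisation and is reversible.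

Step 6
Reactants: 11 7-bromo-2,2-dimethyl-6-(3-methylbut-2-en-1-yl)-2H-chromen-5-ol; 12 4-ethenylphenyl acetate (4-acetoxystyrene)
Product: 15 7-[2-(4-hydroxyphenyl)ethyl]-2,2-dimethyl-6-(3-methylbut-2-en-1-yl)-2H-chromen-5-ol, via alkylborane 13 (not isolated), via aryl acetate 14 (not isolated)
Conditions: a) 12 (1.6 equiv), 9-BBN-H (1.5 equiv), THF, 0 °C to rt; b) 11, PdCl2(dppf) (5 mol %), aq. K3PO4, THF/DMF, 60 °C; c) aq. NaOH, MeOH, rt, Ar; aq. NH4Cl
Reagents that add atoms: none
Why: 9-BBN-H adds to the styrene with anti-Markovnikov selectivity to give the primary alkylborane 13, which after activation by aqueous phosphate transfers its alkyl group to the arylpalladium bromide formed from 11 (B-alkyl Suzuki–Miyaura coupling), and the final hydroxide treatment saponifies the aryl acetate of 14; the prenyl and chromene alkenes never meet a B–H bond because 12 is used in slight excess over 9-BBN-H.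

**Compound list**

1 | 4-bromo-2,6-dimethoxybenzaldehyde | COc1cc(Br)cc(OC)c1C=O | starting material
2 | 4-bromo-2,6-dihydroxybenzaldehyde | O=Cc1c(O)cc(Br)cc1O | intermediate
3 | 2-methylbut-3-en-2-ol | C=CC(C)(C)O | starting material
4 | tert-butyl 2-methylbut-3-en-2-yl carbonate | C=CC(C)(C)OC(=O)OC(C)(C)C | intermediate
5 | 4-bromo-2-hydroxy-6-[(2-methylbut-3-en-2-yl)oxy]benzaldehyde | C=CC(C)(C)Oc1cc(Br)cc(O)c1C=O | intermediate
6 | (2-methylprop-1-en-1-yl)boronic acid | CC(C)=CB(O)O | starting material
7 | 5-bromo-2-[1-(dibenzylamino)-3-methylbut-2-en-1-yl]-3-[(2-methylbut-3-en-2-yl)oxy]phenol (racemic Mannich base) | C=CC(C)(C)Oc1cc(Br)cc(O)c1C(C=C(C)C)N(Cc1ccccc1)Cc1ccccc1 | intermediate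
8 | (6Z)-3-bromo-6-(3-methylbut-2-en-1-ylidene)-5-[(2-methylbut-3-en-2-yl)oxy]cyclohexa-2,4-dien-1-one (ortho-quinone methide) | O=C1C=C(Br)C=C(OC(C)(C)C=C)/C1=C/C=C(C)C | intermediate
9 | 7-bromo-2,2-dimethyl-5-[(2-methylbut-3-en-2-yl)oxy]-2H-chromene | C=CC(C)(C)Oc1cc(Br)cc2c1C=CC(C)(C)O2 | intermediate
10 | 7-bromo-2,2-dimethyl-6-(3-methylbut-2-en-1-yl)-2H-chromen-5(6H)-one (racemic dienone) | O=C1C(CC=C(C)C)C(Br)=CC2=C1C=CC(C)(C)O2 | intermediate
11 | 7-bromo-2,2-dimethyl-6-(3-methylbut-2-en-1-yl)-2H-chromen-5-ol | CC(C)=CCc1c(Br)cc2c(c1O)C=CC(C)(C)O2 | intermediate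
12 | 4-ethenylphenyl acetate (4-acetoxystyrene) | CC(=O)Oc1ccc(C=C)cc1 | starting material
13 | 4-[2-(9-borabicyclo[3.3.1]nonan-9-yl)ethyl]phenyl acetate | CC(=O)Oc1ccc(CCB2C3CCCC2CCC3)cc1 | intermediate
14 | 4-{2-[5-hydroxy-2,2-dimethyl-6-(3-methylbut-2-en-1-yl)-2H-chromen-7-yl]ethyl}phenyl acetate | CC(C)=CCc1c(CCc2ccc(OC(C)=O)cc2)cc2c(c1O)C=CC(C)(C)O2 | intermediate
15 | 7-[2-(4-hydroxyphenyl)ethyl]-2,2-dimethyl-6-(3-methylbut-2-en-1-yl)-2H-chromen-5-ol | CC(C)=CCc1c(CCc2ccc(O)cc2)cc2c(c1O)C=CC(C)(C)O2 | target

**Step count**

Total step count: 6. Longest linear sequence: 5 steps (steps 1, 3, 4, 5 and 6; step 2 is a one-step side branch).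

**Steps most likely to fail, with fallbacks**

Step 4. The [3,3] shift of the allyl ether may set in before the pyran ring has closed, which would free the second phenol and scramble the direction of ring closure. Iminium formation at the doubly ortho-substituted formyl group may also stall. The fallback sets out from 5 and makes the same two bonds in two cold operations without amine or boron. Addition of 2-methylprop-1-enylmagnesium bromide (2.2 equiv, THF, −78 to 0 °C; the first equivalent is spent on the phenol) should give 5-bromo-2-(1-hydroxy-3-methylbut-2-en-1-yl)-3-[(2-methylbut-3-en-2-yl)oxy]phenol F1. Stirring this doubly activated benzylic, allylic alcohol with catalytic pyridinium p-toluenesulfonate (or on silica gel) in CH2Cl2 at room temperature should ionise it to the ortho-quinone methide 8, which closes to 9, where the route is rejoined.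

Step 3. The phenoxide may attack the unsubstituted allyl terminus, or the catalyst may re-ionise the product, so that the linear prenyl ether accumulates. Double alkylation and insertion of palladium into the C–Br bond are further ways to lose material. The fallback sets out from 2 and builds the ether without allyl-palladium chemistry. Copper-catalysed O-propargylation with 3-chloro-3-methylbut-1-yne (CuCl2 cat., DBU, MeCN, 0 °C) should give 4-bromo-2-hydroxy-6-[(2-methylbut-3-yn-2-yl)oxy]benzaldehyde F2. Semihydrogenation of the terminal alkyne (H2, Pd/CaCO3 poisoned with Pb(OAc)2, quinoline, EtOAc, rt) should then give 5, where the route is rejoined.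

Step 5. The allyl group may migrate to the substituted ring-fusion carbon C4a and move on by a second shift to C8, or it may be lost as isoprene on heating. The fallback sets out from 9 and replaces the sigmatropic shift by an ionic C-alkylation. Removal of the allyl group with Pd(PPh3)4 (cat.) and morpholine in THF at room temperature should give 7-bromo-2,2-dimethyl-2H-chromen-5-ol F3. Its sodium phenoxide (NaH, toluene, 0 °C to rt) should take up prenyl bromide at C6, the only free ortho carbon, through the tight ion pair (ortho-selective C-alkylation of phenoxides in non-polar solvents) to give 11, where the route is rejoined.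

**Further compounds**

F1 | step 4 | 5-bromo-2-(1-hydroxy-3-methylbut-2-en-1-yl)-3-[(2-methylbut-3-en-2-yl)oxy]phenol (racemic) | C=CC(C)(C)Oc1cc(Br)cc(O)c1C(O)C=C(C)C
F2 | step 3 | 4-bromo-2-hydroxy-6-[(2-methylbut-3-yn-2-yl)oxy]benzaldehyde | C#CC(C)(C)Oc1cc(Br)cc(O)c1C=O
F3 | step 5 | 7-bromo-2,2-dimethyl-2H-chromen-5-ol | Oc1cc(Br)cc2c1C=CC(C)(C)O2
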